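I chose to count the substrate still left in the flask, not the products made, and to ask what share of the consumed substrate becomes other mono adduct.

| flask | substrate | coupling partner | scavenger | remark | time |
|---|---|---|---|---|---|
| alder | 0.40 M | 1.2 M | 0.60 M | the very flask that is asked about, followed so far |  |
| oak | 0.40 M | 0.60 M | 0.60 M | run made earlier |  |
| flask | 0.40 M | 1.20 M | 0.600 M |  | 2.5 min |

| run | time / s | other mono adduct / % | first product / % |
|---|---|---|---|
| alder | 10.0 | 10.5 | 11.6 |
| alder | 20.0 | 17.8 | 19.4 |
| alder | 40.0 | 27.0 | 23.3 |
| alder | 50.0 | 29.8 | 24.4 |
| alder | 80.0 | 35.2 | 22.7 |
| oak | 10.0 | 5.7 | 6.7 |
| oak | 15.0 | 7.6 | 9.2 |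
| oak | 30.0 | 13.8 | 14.9 |
| oak | 60.0 | 21.5 | 20.3 |
| oak | 120 | 29.8 | 24.3 |

(readings scatter by 0.5 percentage points)

- released group is meant together with its idle adduct and crystals
- solid, in amounts per volume of the solution: crystals
- the analysis behind the earlier runs scatters by 0.5 percentage points, standard deviation
- steps that have been proposed: coupling partner + released group <-> idle adduct; substrate + released group -> side product; scavenger + released group -> scavenged by-product; substrate + coupling partner -> other mono adduct + released group; coupling partner + other mono adduct -> double product + released group; coupling partner + first product -> double product + released group; substrate + coupling partner -> first product + released group; crystals <-> released group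

- equivalents of coupling partner to substrate, everything else as given, that leave most other mono adduct at 2.5 min
- the amount of other mono adduct then, in percent of the substrate charged
- the amount of other mono adduct with the amounts as given

In alder at 10.0 s the readings are 10.5 % of other mono adduct and 11.6 % of first product. From these I took the share of consumed substrate that becomes other mono adduct, the selectivity, as 0.475. Oak, with half the coupling partner, gives 0.460 at the same time, about the same, so I treated the share as independent of [coupling partner].

Taking double product as negligible that early, the same alder reading gives the fraction of substrate left, and from it a rate constant per unit of [coupling partner]: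

k = ln(1/fraction left) / ([coupling partner] × time) = 0.0208 M⁻¹ s⁻¹

Each substrate consumed takes one coupling partner and each onward step to double product takes another, so [coupling partner] falls through the run; for the asked flask I took its charge minus the substrate charge, 0.800 M, as a rough mean level over the run and not as what remains at the end. That makes the decay pseudo-first-order:

τ = 1 / (k[coupling partner]) = 60.1 s

fraction left at 2.5 min = exp(−time/τ) = 8.23 %

other mono adduct = share × (1 − fraction left) = 43.6 %

The substrate left was worth a further 3.9 percentage points, so I expected little from extra coupling partner.

The forecast, made by someone else from the same runs, differs from my figure: 36.2 % as charged and a best of 36.8 % at 2.6 equiv, with the given charge “slightly past the flat peak”.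

The flask gave 38.6 % as charged, and 38.9 % at 3.51 equiv, a gain of 0.30 points.

    coupling partner + released group ⇌ idle adduct, settled at all times (K = 0.900 M⁻¹)
    substrate + released group → side product (k = 0.0361 M⁻¹ s⁻¹)
    scavenger + released group → scavenged by-product (k = 1.21 M⁻¹ s⁻¹)
    substrate + coupling partner → other mono adduct + released group (k = 0.0105 M⁻¹ s⁻¹)
    coupling partner + other mono adduct → double product + released group (k = 7.62 × 10⁻⁴ M⁻¹ s⁻¹)
    coupling partner + first product → double product + released group (k = 0.0156 M⁻¹ s⁻¹)
    substrate + coupling partner → first product + released group (k = 0.0132 M⁻¹ s⁻¹)
    crystals ⇌ released group, rate k8*(cs8 - [released group]) while solid is left; crystals form when [released group] > cs8 (solubility = 0.390 M, k = 0.890 s⁻¹)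

In the flask, 5.05 % of the substrate was left at 2.50 min, less than my 8.23 %. The share then gives 45.1 % against the 38.6 % found, so other mono adduct per substrate consumed was 0.407, below 0.475. The neighbouring flask, the same recipe with 0.30 M of coupling partner, less than the substrate charge, kept 53.5 % of its substrate at 2.50 min. The same reckoning there gives 22.1 %, and the neighbouring flask held 20.0 % of other mono adduct.

The data are simulated from invented constants, noise included.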